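1. I began with a subtraction on these runs.

| setting | birch | larch | west | east | north-west |
|---|---|---|---|---|---|
| substrate | 36 mM | 36 mM | 36 mM | 36 mM | 36 mM |
| partner | 0.55 equiv | 0.83 equiv | 1.10 equiv | 1.10 equiv | 1.10 equiv |
| free catalyst | 0.26 mol% | 0.26 mol% | 0.26 mol% | 0.26 mol% | 0.26 mol% |
| second catalyst | 10 mol% | 10 mol% | 10 mol% | 10 mol% | 10 mol% |
| impurity | 2.8 mM | 2.8 mM | 2.8 mM | 2.8 mM | 2.8 mM |
| temperature | −5 °C | 12 °C | 0 °C | 25 °C |  |
| remark | run made earlier | run made earlier |  |  | at 0 °C until 12 min, from then on at 25 °C |
| time |  |  | 1.0 h | 1.0 h | 1.0 h |

| run | time / min | target / % | substrate / % |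
|---|---|---|---|
| birch | 2.50 | 1.4 | 92.5 |
| birch | 8.00 | 7.0 | 81.8 |
| birch | 15.0 | 12.8 | 64.6 |
| birch | 20.0 | 14.6 | 57.0 |
| birch | 30.0 | 19.9 | 42.9 |
| birch | 40.0 | 23.4 | 31.5 |
| birch | 50.0 | 22.6 | 25.7 |
| larch | 1.33 | 5.8 | 85.0 |
| larch | 4.00 | 9.6 | 64.9 |
| larch | 8.00 | 12.0 | 41.4 |
| larch | 12.0 | 11.2 | 26.4 |
| larch | 15.0 | 11.2 | 19.4 |
| larch | 20.0 | 9.2 | 12.1 |
| larch | 30.0 | 12.7 | 0.7 |

(each reading ± 1 percentage point)
- what was read earlier has a scatter of 1 percentage point, one standard deviation
- the best flask by amount of target, in percent of the substrate charged; "all alike" if 1.5 percentage points covers them all (west / east / north-west / all alike)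
- amount of target at the end, in percent of the substrate charged, west
- amount of target at the end, in percent of the substrate charged, east
- amount of target at the end, in percent of the substrate charged, north-west

Birch's last two readings of target average 23.0% of the substrate charged, against 0.55 equiv of partner. Larch's readings from 8.00 min on average 11.3%, against 0.83 equiv. I guessed that the gap in each run between partner charged and target was partner lost another way, though no run measured partner.

2. So I folded each run into one number, the partner odds: target formed per unit of partner that did not become target. Birch gave 0.719, and warmer larch gave a smaller 0.157.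

3. Those runs changed partner and temperature together, so I assumed that the odds followed temperature and shrank by a constant factor per degree. West's odds came to 0.459, giving 34.6% of target. East, an extrapolation, came to 0.0490, giving 5.14%.

4. North-west tested the single number, and it needed a clock as well. In the readings, target stopped rising near 40.0 min in birch and 8.00 min in larch, which put my estimate of west's stop near 24.9 min. The change therefore came about half way through, and weighting the two yields by time gave 19.3%. I chose west, whose reckoned yield was higher than the reckoned yield of either other flask.

5. The forecast chose west, with 38% there, 4% in east and 26% in north-west, on a different ground from mine: “the productive catalyst dies”.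

6. The flasks gave 31.0% in west, 5.92% in east and 22.6% in north-west, so west came first.

    substrate + free catalyst → free catalyst + intermediate (k = 7.60 /M/s, Ea = 51.0 kJ/mol)
    partner + second catalyst + intermediate → second catalyst + target (k = 150 /M²/s, Ea = 36.0 kJ/mol)
    second catalyst + impurity → spent catalyst (k = 11.0 /M/s, Ea = 41.0 kJ/mol)
    partner → decomposed reagent (k = 0.00150 /s, Ea = 85.0 kJ/mol)
    (constants at 0 °C)

At 1.00 h, west held 0% of partner, the limiting reagent for target, and 28.4 mM of decomposed reagent. West's odds had put the partner lost at 27.1 mM.

7. A neighbour of west, charged with 17 mol% of second catalyst, has the same temperature and partner, so the odds again give 34.6% of target and 27.1 mM lost. The computed flask gave more target, 42.6%, with 24.3 mM of decomposed reagent.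

The data come from a simulation on assumed constants; scatter was added.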